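**Strategy.** Everything rests on cutting the two exocyclic C–C bonds at neighbouring ring carbons of the cyclopropane: C2(quaternary)–CH2 of the homofarnesyl chain and C3(H)–CH= of the C19 alkenyl group. The key step exploits the fact that these two groups are cis to each other and trans to the CH2OH on ring carbon C1, the signature of a syn addition across a cyclopropene C=C anti to its C1 substituent. In one operation, copper-catalysed carbomagnesiation, zinc exchange and Negishi coupling join three components and set both new stereocentres. The precursor is the bulky silyl ether of enantiopure (R)-(2-methylcycloprop-2-enyl)methanol, secured by resolution and not by asymmetric catalysis.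

Key step: step 13

**Remarks on the chemistry**

- Ring numbering used throughout: C1 carries CH2OH, C2 carries the methyl group and the homofarnesyl chain, C3 carries the alkenyl group. The target is (1R,2R,3R): methyl cis to CH2OH, chain and alkenyl trans to it.
- The structures of the three coupling partners were checked against the target SMILES. The (R)-cyclopropene maps onto (1R,2R,3R) by anti addition, and all alkene geometries agree, so no structure needed correction.
- Assumption: cyclopropenation of a small 1-alkyne with a simple diazoacetate under chiral dirhodium carboxamidate catalysis is expected to give only moderate enantiomeric excess, and the oily products cannot be upgraded by crystallisation. The racemic acid is therefore resolved through covalent oxazolidinone diastereomers. The configuration of the imide taken on is to be confirmed by X-ray crystallography, with the auxiliary as internal reference.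
- The TBDPS ether is kept because it is bulky, weakly Lewis basic, UV-active and makes the C5 cyclopropene non-volatile. THF is used in the key step to compete with any oxygen–metal chelation.

**Route**

Step 1
Reactants: 1 propyne; 2 ethyl diazoacetate
Product: 3 ethyl 2-methylcycloprop-2-ene-1-carboxylate (racemic)
Conditions: Rh2(OAc)4 (0.5 mol%), 1 (3 equiv, condensed), CH2Cl2, 0 °C → rt, 2 added over 10 h
Reagents that add atoms: none
Why: Dirhodium-carbenoid [2+1] cycloaddition (cyclopropenation) of a terminal alkyne with a diazoacetate under slow addition is the standard entry to 2-alkylcycloprop-2-ene-1-carboxylates; the product is racemic and its stereocentre is sorted in step 3.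

Step 2
Reactants: 3 ethyl 2-methylcycloprop-2-ene-1-carboxylate (racemic)
Product: 4 2-methylcycloprop-2-ene-1-carboxylic acid (racemic)
Conditions: KOH, MeOH–H2O, rt; then aq HCl to pH 2, 0 °C, Et2O extraction, used as a solution
Reagents that add atoms: potassium hydroxide, [K+].[OH-]
Why: Ester saponification at room temperature leaves the strained, non-conjugated C=C untouched, and the acid is kept in solution and used at once because small cyclopropene acids are volatile and prone to ene dimerisation.

Step 3
Reactants: 4 2-methylcycloprop-2-ene-1-carboxylic acid (racemic)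
Product: 6 (4S)-4-benzyl-3-[(1R)-2-methylcycloprop-2-ene-1-carbonyl]-1,3-oxazolidin-2-one, via mixed pivalic anhydride 5 (not isolated)
Conditions: PivCl, Et3N, THF, −20 °C; then LiCl, (S)-4-benzyl-1,3-oxazolidin-2-one, −20 °C → rt; SiO2 separation of the two diastereomers
Reagents that add atoms: (S)-4-benzyl-1,3-oxazolidin-2-one, O=C1N[C@@H](Cc2ccccc2)CO1
Why: N-Acylation of an Evans-type oxazolidinone through the pivalic mixed anhydride turns the enantiomers into covalent diastereomers that should separate on silica (a classical resolution known for cyclopropene carboxylic acids); no stereocentre is made, and C1 cannot epimerise because its carbanion would be an antiaromatic cyclopropenyl anion.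

Step 4
Reactants: 6 (4S)-4-benzyl-3-[(1R)-2-methylcycloprop-2-ene-1-carbonyl]-1,3-oxazolidin-2-one
Product: 7 [(1R)-2-methylcycloprop-2-en-1-yl]methanol
Conditions: LiBH4, MeOH (1 equiv), Et2O, 0 °C; auxiliary removed on a short SiO2 pad (pentane–Et2O), solution concentrated cold
Reagents that add atoms: none
Why: Reductive cleavage of the N-acyloxazolidinone with LiBH4 gives the primary alcohol and returns the auxiliary, the isolated cyclopropene C=C being inert to borohydride and the stereocentre untouched.

Step 5
Reactants: 7 [(1R)-2-methylcycloprop-2-en-1-yl]methanol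
Product: 8 tert-butyl{[(1R)-2-methylcycloprop-2-en-1-yl]methoxy}diphenylsilane
Conditions: TBDPSCl, imidazole, CH2Cl2, 0 °C → rt
Reagents that add atoms: tert-butyl(chloro)diphenylsilane, CC(C)(C)[Si](Cl)(c1ccccc1)c1ccccc1
Why: Imidazole-promoted silylation of a primary alcohol installs the bulky, weakly coordinating group that blocks one face of the cyclopropene in step 13.

Step 6
Reactants: 1 propyne; 9 (2E,6E)-farnesyl bromide
Product: 12 (5E,9E)-6,10,14-trimethylpentadeca-5,9,13-trien-1-yne, via 1,3-dilithiopropyne 10 (not isolated), via lithium acetylide 11 (not isolated)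
Conditions: 1 (1.5 equiv), n-BuLi (3.0 equiv), TMEDA, Et2O–hexane, −78 → 0 °C; then 9, −78 °C → rt; H2O
Reagents that add atoms: none
Why: Propargylation of an allylic halide with 1,3-dilithiopropyne: the sp3 carbanion end is the more nucleophilic and displaces the primary allylic bromide at the alpha carbon (SN2) with the E geometry kept, and the acetylide end is protonated on quench.

Step 7
Reactants: 12 (5E,9E)-6,10,14-trimethylpentadeca-5,9,13-trien-1-yne
Product: 14 (1E,5E,9E)-1-iodo-2,6,10,14-tetramethylpentadeca-1,5,9,13-tetraene, via alkenyldimethylalane 13 (not isolated)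
Conditions: Me3Al (2 equiv), Cp2ZrCl2 (0.25 equiv), CH2Cl2, 0 °C → rt; then I2, THF, −30 → 0 °C
Reagents that add atoms: trimethylaluminium, C[Al](C)C; iodine, II
Why: Negishi zirconium-catalysed methylalumination adds methyl and aluminium syn across the terminal alkyne with methyl on the internal carbon, and iodinolysis of the C–Al bond with retention gives the E-alkenyl iodide; the isolated trisubstituted alkenes do not carbometalate.

Step 8
Reactants: 15 (2E,6E)-farnesol
Product: 16 (2E,6E)-farnesal
Conditions: TEMPO (10 mol%), PhI(OAc)2 (1.1 equiv), CH2Cl2, rt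
Reagents that add atoms: none
Why: Oxoammonium (TEMPO/PhI(OAc)2) oxidation of the allylic alcohol stops at the aldehyde and should not isomerise the 2E double bond.

Step 9
Reactants: 16 (2E,6E)-farnesal
Product: 17 (3E,7E)-4,8,12-trimethyltrideca-1,3,7,11-tetraene
Conditions: Ph3PCH3Br, n-BuLi, THF, 0 °C; then 16, 0 °C → rt
Reagents that add atoms: methyltriphenylphosphonium bromide, C[P+](c1ccccc1)(c1ccccc1)c1ccccc1.[Br-]
Why: Wittig methylenation of the enal with the non-stabilised ylide gives the terminal diene without touching the trisubstituted alkenes.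

Step 10
Reactants: 17 (3E,7E)-4,8,12-trimethyltrideca-1,3,7,11-tetraene
Product: 19 (3E,7E)-4,8,12-trimethyltrideca-3,7,11-trien-1-ol (homofarnesol), via B-homofarnesyl-9-BBN 18 (not isolated)
Conditions: 9-BBN (1.1 equiv), THF, 0 °C → rt; then NaOH, 30% H2O2, 0 °C → rt
Reagents that add atoms: hydrogen peroxide, OO
Why: Hydroboration–oxidation: 9-BBN adds anti-Markovnikov to the monosubstituted terminal C=C only, the trisubstituted alkenes being far slower, and alkaline peroxide oxidises the C–B bond with retention.

Step 11
Reactants: 19 (3E,7E)-4,8,12-trimethyltrideca-3,7,11-trien-1-ol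
Product: 20 (3E,7E)-1-bromo-4,8,12-trimethyltrideca-3,7,11-triene (homofarnesyl bromide)
Conditions: CBr4, PPh3, CH2Cl2, 0 °C
Reagents that add atoms: carbon tetrabromide, BrC(Br)(Br)Br
Why: Appel bromination converts the primary alcohol to the bromide by SN2 displacement of the oxyphosphonium under neutral conditions that leave the alkenes alone.

Step 12
Reactants: 20 (3E,7E)-1-bromo-4,8,12-trimethyltrideca-3,7,11-triene
Product: 21 (E,E)-homofarnesylmagnesium bromide (THF solution, titrated)
Conditions: Mg turnings (activated with BrCH2CH2Br), THF, rt → 35 °C, slow addition of 20; titration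
Reagents that add atoms: magnesium, [Mg]
Why: Grignard formation by insertion of magnesium into the primary C–Br bond; the homoallyl-to-cyclopropylcarbinyl rearrangement would need a tertiary carbanion and should not scramble the 3E alkene.

Step 13
Reactants: 8 tert-butyl{[(1R)-2-methylcycloprop-2-en-1-yl]methoxy}diphenylsilane; 21 (E,E)-homofarnesylmagnesium bromide; 14 (1E,5E,9E)-1-iodo-2,6,10,14-tetramethylpentadeca-1,5,9,13-tetraene
Product: 24 O-tert-butyldiphenylsilyl ether of the target (1R,2R,3R), via cyclopropylmagnesium bromide 22 (not isolated), via cyclopropylzinc bromide 23 (not isolated)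
Conditions: 8 (1.05 equiv), 21 (1.00 equiv), CuI (10 mol%), THF, −40 → −10 °C; ZnBr2 (1.1 equiv), THF, 0 °C; 14 (0.9 equiv), Pd(PPh3)4 (5 mol%), THF, rt → 45 °C
Reagents that add atoms: none
Why: A homofarnesylcopper species formed from 21 and catalytic CuI adds syn across the strained C=C of 8, carbon to the methyl-bearing carbon (new quaternary C2) and metal to the CH carbon (C3), and exchange with further 21 releases cyclopropylmagnesium 22 and turns the copper over, strain release making the addition fast and irreversible. ZnBr2 then gives cyclopropylzinc 23, which enters a Negishi cycle (oxidative addition of 14 to zerovalent palladium, transmetalation, reductive elimination) to form the C3–alkenyl bond. The closest known reaction type is the copper-catalysed carbomagnesiation of 3-substituted cyclopropenes followed by electrophilic trapping or palladium-catalysed coupling of the configurationally stable cyclopropyl metal. No ring is closed; the three-membered ring of 8 is carried through intact. Both new stereocentres are controlled by the single C1 centre of 8: the bulky, weakly Lewis-basic CH2OTBDPS group shields its own face, so chain and metal enter anti to it and hence cis to each other, and the C3–metal bond passes to zinc, palladium and carbon with retention, as does the E geometry of 14. The step needs regioselectivity (secured by formation of the less substituted, secondary cyclopropyl metal), facial selectivity (secured by the silyl ether in THF) and chemoselectivity (secured by near-equimolar, titrated 21 so that no homofarnesylzinc competes for 14, and by the inertness of the isolated trisubstituted alkenes).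

Step 14
Reactants: 24 O-tert-butyldiphenylsilyl ether of the target
Product: 25 [(1R,2R,3R)-2-methyl-2-[(3E,7E)-4,8,12-trimethyltrideca-3,7,11-trien-1-yl]-3-[(1E,5E,9E)-2,6,10,14-tetramethylpentadeca-1,5,9,13-tetraen-1-yl]cyclopropyl]methanol (target)
Conditions: Bu4NF (1.5 equiv), THF, 0 °C → rt; chromatography on Et3N-deactivated SiO2
Reagents that add atoms: none
Why: Fluoride-mediated cleavage of the Si–O bond (silyl ether deprotection) runs under basic conditions, avoiding acid that would ionise the cyclopropylcarbinyl alcohol, and touches no stereocentre.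

**Compound list**

1 | propyne | CC#C | starting material
2 | ethyl diazoacetate | CCOC(=O)C=[N+]=[N-] | starting material
3 | ethyl 2-methylcycloprop-2-ene-1-carboxylate (racemic) | CCOC(=O)C1C=C1C | intermediate
4 | 2-methylcycloprop-2-ene-1-carboxylic acid (racemic) | CC1=CC1C(=O)O | intermediate
5 | 2-methylcycloprop-2-ene-1-carboxylic pivalic anhydride (racemic mixed anhydride) | CC1=CC1C(=O)OC(=O)C(C)(C)C | intermediate (not isolated)
6 | (4S)-4-benzyl-3-[(1R)-2-methylcycloprop-2-ene-1-carbonyl]-1,3-oxazolidin-2-one | CC1=C[C@H]1C(=O)N2[C@@H](Cc3ccccc3)COC2=O | intermediate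
7 | [(1R)-2-methylcycloprop-2-en-1-yl]methanol | CC1=C[C@H]1CO | intermediate
8 | tert-butyl{[(1R)-2-methylcycloprop-2-en-1-yl]methoxy}diphenylsilane (key-step precursor) | CC1=C[C@H]1CO[Si](c2ccccc2)(c3ccccc3)C(C)(C)C | intermediate
9 | (2E,6E)-farnesyl bromide, (2E,6E)-1-bromo-3,7,11-trimethyldodeca-2,6,10-triene | CC(C)=CCC/C(C)=C/CC/C(C)=C/CBr | starting material
10 | 1,3-dilithiopropyne | [Li]CC#C[Li] | intermediate (not isolated)
11 | lithium acetylide of 12, lithium (5E,9E)-6,10,14-trimethylpentadeca-5,9,13-trien-1-yn-1-ide | [Li]C#CCC/C=C(\C)CC/C=C(\C)CCC=C(C)C | intermediate (not isolated)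
12 | (5E,9E)-6,10,14-trimethylpentadeca-5,9,13-trien-1-yne | C#CCC/C=C(\C)CC/C=C(\C)CCC=C(C)C | intermediate
13 | dimethyl[(1E,5E,9E)-2,6,10,14-tetramethylpentadeca-1,5,9,13-tetraen-1-yl]alane (Al and 2-methyl cis) | C[Al](C)/C=C(\C)CC/C=C(\C)CC/C=C(\C)CCC=C(C)C | intermediate (not isolated)
14 | (1E,5E,9E)-1-iodo-2,6,10,14-tetramethylpentadeca-1,5,9,13-tetraene | I/C=C(\C)CC/C=C(\C)CC/C=C(\C)CCC=C(C)C | intermediate
15 | (2E,6E)-farnesol | CC(C)=CCC/C(C)=C/CC/C(C)=C/CO | starting material
16 | (2E,6E)-farnesal | CC(C)=CCC/C(C)=C/CC/C(C)=C/C=O | intermediate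
17 | (3E,7E)-4,8,12-trimethyltrideca-1,3,7,11-tetraene | CC(C)=CCC/C(C)=C/CC/C(C)=C/C=C | intermediate
18 | 9-[(3E,7E)-4,8,12-trimethyltrideca-3,7,11-trien-1-yl]-9-borabicyclo[3.3.1]nonane | CC(C)=CCC/C(C)=C/CC/C(C)=C/CCB1C2CCCC1CCC2 | intermediate (not isolated)
19 | (3E,7E)-4,8,12-trimethyltrideca-3,7,11-trien-1-ol (homofarnesol) | CC(C)=CCC/C(C)=C/CC/C(C)=C/CCO | intermediate
20 | (3E,7E)-1-bromo-4,8,12-trimethyltrideca-3,7,11-triene (homofarnesyl bromide) | BrCC/C=C(\C)CC/C=C(\C)CCC=C(C)C | intermediate
21 | (E,E)-homofarnesylmagnesium bromide | Br[Mg]CC/C=C(\C)CC/C=C(\C)CCC=C(C)C | intermediate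
22 | cyclopropylmagnesium bromide: 24 with MgBr in place of the alkenyl group on C3, Mg cis to the homofarnesyl chain and trans to CH2OTBDPS | Br[Mg][C@@H]1[C@@H](CO[Si](c2ccccc2)(c3ccccc3)C(C)(C)C)[C@]1(C)CC/C=C(\C)CC/C=C(\C)CCC=C(C)C | intermediate (not isolated)
23 | cyclopropylzinc bromide: same skeleton and configuration as 22 with ZnBr on C3 | Br[Zn][C@@H]1[C@@H](CO[Si](c2ccccc2)(c3ccccc3)C(C)(C)C)[C@]1(C)CC/C=C(\C)CC/C=C(\C)CCC=C(C)C | intermediate (not isolated)
24 | tert-butyl{[(1R,2R,3R)-2-methyl-2-[(3E,7E)-4,8,12-trimethyltrideca-3,7,11-trien-1-yl]-3-[(1E,5E,9E)-2,6,10,14-tetramethylpentadeca-1,5,9,13-tetraen-1-yl]cyclopropyl]methoxy}diphenylsilane (key-step product) | CC(C)=CCC/C(C)=C/CC/C(C)=C/CC/C(C)=C/[C@@H]1[C@@H](CO[Si](c2ccccc2)(c3ccccc3)C(C)(C)C)[C@]1(C)CC/C=C(\C)CC/C=C(\C)CCC=C(C)C | intermediate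
25 | [(1R,2R,3R)-2-methyl-2-[(3E,7E)-4,8,12-trimethyltrideca-3,7,11-trien-1-yl]-3-[(1E,5E,9E)-2,6,10,14-tetramethylpentadeca-1,5,9,13-tetraen-1-yl]cyclopropyl]methanol; methyl cis, chain and alkenyl trans to CH2OH | CC(C)=CCC/C(C)=C/CC/C(C)=C/CC/C(C)=C/[C@@H]1[C@@H](CO)[C@]1(C)CC/C=C(\C)CC/C=C(\C)CCC=C(C)C | target

**Step count and risk**

Total steps: 14. Longest linear sequence: 7 steps (steps 1–5, 13, 14; the homofarnesyl arm, steps 8–12, 13, 14, is equally long). The iodide arm is 2 steps (6, 7).

Steps most likely to fail:

1. Step 13. What may go wrong: slow transmetalation or reductive elimination at the hindered secondary cyclopropylzinc next to a quaternary carbon, so that protodemetalation or homocoupling takes over; or erosion of facial selectivity if the ether oxygen guides the copper reagent to its own face. Fallback: the two bond formations are separated. Setting out from 8 and 21, cyclopropylmagnesium 22 is generated as in the first stage and quenched with 2-isopropoxy-4,4,5,5-tetramethyl-1,3,2-dioxaborolane to give the pinacol cyclopropylboronate F1. This is isolated, freed from any facial isomer and checked by NOE. Suzuki–Miyaura coupling of F1 with 14 (Pd(OAc)2, SPhos, K3PO4, toluene–H2O, 80 °C), a coupling known to go with retention for cyclopropylboron reagents, comes back to the route at 24.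

2. Step 3. What may go wrong: incomplete chromatographic separation of the two imide diastereomers, or loss of the small acid before acylation. Fallback: setting out from 3, iBu2AlH reduction (CH2Cl2, −78 °C) gives the racemic alcohol F2, and TBDPSCl/imidazole gives the racemic silyl ether F3. The UV-active F3 is resolved by preparative supercritical-fluid chromatography on a cellulose tris(3,5-dimethylphenylcarbamate) phase. The (R)-enantiomer, identified by correlation with a sample made through 6, comes back to the route at 8.

3. Step 12. What may go wrong: Wurtz homocoupling during magnesium insertion and an unreliable titre, which upsets the stoichiometry on which the chemoselectivity of step 13 depends. Fallback: setting out from 19, I2/PPh3/imidazole gives homofarnesyl iodide F4. Iodine–lithium exchange with t-BuLi (2 equiv, Et2O–pentane, −78 °C) gives homofarnesyllithium F5, and transmetalation with MgBr2·OEt2 comes back to the route at 21.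

**Further compounds**

F1 | step 13 | 4,4,5,5-tetramethyl-2-[2-methyl-3-(tert-butyldiphenylsilyloxymethyl)-2-homofarnesylcyclopropyl]-1,3,2-dioxaborolane, boron cis to the chain and trans to CH2OTBDPS | CC1(C)OB(OC1(C)C)[C@@H]2[C@@H](CO[Si](c3ccccc3)(c4ccccc4)C(C)(C)C)[C@]2(C)CC/C=C(\C)CC/C=C(\C)CCC=C(C)C
F2 | step 3 | (2-methylcycloprop-2-en-1-yl)methanol (racemic) | CC1=CC1CO
F3 | step 3 | tert-butyl[(2-methylcycloprop-2-en-1-yl)methoxy]diphenylsilane (racemic) | CC1=CC1CO[Si](c2ccccc2)(c3ccccc3)C(C)(C)C
F4 | step 12 | (3E,7E)-1-iodo-4,8,12-trimethyltrideca-3,7,11-triene (homofarnesyl iodide) | ICC/C=C(\C)CC/C=C(\C)CCC=C(C)C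
F5 | step 12 | (E,E)-homofarnesyllithium | [Li]CC/C=C(\C)CC/C=C(\C)CCC=C(C)C
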